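**Retrosynthetic overview**

1. Labels: ring A is the syringyl ring with C7 (carbinol), C8 and C9 (CH2OH); ring B is the aryl ether ring, joined through O4' and carrying C7'–C9'. The strategy rests on C8, which bears three different partners: the ether oxygen O4' of ring B, the benzylic carbinol carbon C7 on ring A, and the hydroxymethyl carbon C9.
2. C8 is therefore traced back to the carbene carbon of ethyl diazoacetate, whose ester carbon is C9. O4'–C8 and C7–C8 are cut together, giving ring B phenol 7, diazo ester 10 and ring A aldehyde 9.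
3. Phenol 7 is cut at C1'–C7' into an aryl Grignard reagent and (S)-benzyl glycidyl ether, which supplies C8' (S). Aldehyde 9 is acetylated syringaldehyde.
4. Both benzene rings are bought and no ring of the target is formed. The only ring made is the temporary dioxolane (step 4), which is opened again in step 7 before the final hydride reduction.

Key step: step 6

Assumption: the facial preference of the BINOL–Zr(OtBu)4 catalyst for this substrate pair is not established. BINOL is used as the enantiomer that delivers the drawn erythro adduct.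

**Route**

Step 1
Reactants: 1 4-bromo-2,6-dimethoxyphenol
Product: 2 2-(benzyloxy)-5-bromo-1,3-dimethoxybenzene
Conditions: BnBr, K2CO3, DMF, 60 °C
Reagents that add atoms: benzyl bromide, BrCc1ccccc1
Why: Williamson ether synthesis (SN2 of the phenoxide on benzyl bromide) removes the acidic O–H that would quench the Grignard reagent of step 2 and installs a group that leaves later by hydrogenolysis.

Step 2
Reactants: 2 2-(benzyloxy)-5-bromo-1,3-dimethoxybenzene; 3 (S)-benzyl glycidyl ether, (2S)-2-[(benzyloxy)methyl]oxirane
Product: 5 (2S)-1-(benzyloxy)-3-[4-(benzyloxy)-3,5-dimethoxyphenyl]propan-2-ol, via arylmagnesium bromide 4 (not isolated)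
Conditions: Mg, I2 (cat.), THF, 50 °C; then 3, CuI (10 mol%), THF, −30 → 0 °C; aq NH4Cl
Reagents that add atoms: magnesium, [Mg] (held in 4 only, absent from 5)
Why: Copper-catalysed Grignard opening of an epoxide: the arylcopper species formed from 4 and CuI attacks the unsubstituted CH2 of 3 by SN2, the C–O bond at the stereocentre is not broken, and the S centre of 3 becomes C8' (2S in 5) unchanged.

Step 3
Reactants: 5 (2S)-1-(benzyloxy)-3-[4-(benzyloxy)-3,5-dimethoxyphenyl]propan-2-ol
Product: 6 (2S)-3-(4-hydroxy-3,5-dimethoxyphenyl)propane-1,2-diol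
Conditions: H2 (1 atm), 10% Pd/C (palladium on carbon), EtOH, rt
Reagents that add atoms: none
Why: Catalytic hydrogenolysis cleaves the aryl and the alkyl benzyl ether in one operation, while the homobenzylic secondary alcohol and the methoxy groups are inert.

Step 4
Reactants: 6 (2S)-3-(4-hydroxy-3,5-dimethoxyphenyl)propane-1,2-diol
Product: 7 4-[[(4S)-2,2-dimethyl-1,3-dioxolan-4-yl]methyl]-2,6-dimethoxyphenol
Conditions: Me2C(OMe)2, PPTS (cat.), acetone, rt
Reagents that add atoms: 2,2-dimethoxypropane, COC(C)(C)OC
Why: Acid-catalysed transketalisation (acetonide formation) closes the five-membered dioxolane on the 1,2-diol and leaves the phenol free, because a phenol gives no stable mixed ketal; the stereocentre is not touched.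

Step 5
Reactants: 8 syringaldehyde (4-hydroxy-3,5-dimethoxybenzaldehyde)
Product: 9 4-acetoxy-3,5-dimethoxybenzaldehyde
Conditions: Ac2O, pyridine, DMAP (cat.), CH2Cl2, 0 °C → rt
Reagents that add atoms: acetic anhydride, CC(=O)OC(C)=O
Why: DMAP-catalysed O-acetylation (nucleophilic acyl substitution) turns the donating para hydroxyl into a withdrawing acetoxy group, which makes the aldehyde a better electrophile for step 6.

Step 6
Reactants: 7 4-[[(4S)-2,2-dimethyl-1,3-dioxolan-4-yl]methyl]-2,6-dimethoxyphenol; 9 4-acetoxy-3,5-dimethoxybenzaldehyde; 10 ethyl diazoacetate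
Product: 13 ethyl (2S,3S)-3-(4-acetoxy-3,5-dimethoxyphenyl)-2-[4-[[(4S)-2,2-dimethyl-1,3-dioxolan-4-yl]methyl]-2,6-dimethoxyphenoxy]-3-hydroxypropanoate (erythro), via oxonium ylide 11 (not isolated), via ester enol 12 (not isolated)
Conditions: 7 (1.0 equiv), 9 (1.5 equiv), Rh2(OAc)4 (2 mol%), Zr(OtBu)4 (20 mol%) premixed with BINOL (24 mol%, as the single enantiomer selected for 13), 4 Å MS, CH2Cl2, 0 °C; 10 (1.5 equiv) added over 8 h by syringe pump
Reagents that add atoms: none
Why: Proposed new method: Rh2(OAc)4 strips N2 from 10 to give an ester-substituted rhodium carbenoid, the phenol oxygen of 7 adds to the carbene carbon (the future C8) to give oxonium ylide 11, and proton transfer turns 11 into ester enol 12, which aldehyde 9, activated on the BINOL-bound zirconium centre, captures at carbon in an aldol addition before 12 can ketonise to the plain O–H insertion product; O4'–C8 and C7–C8 thus form in one flask and C9 is the ester carbonyl carbon of 10. The closest known reaction type is the three-component coupling of aryldiazoacetates, alcohols and aromatic aldehydes under Rh2(OAc)4 and a chiral zirconium binaphtholate through trapped oxonium ylides, which has not been shown for an acceptor-only diazoacetate, a 2,6-disubstituted phenol or an oxygen-rich benzaldehyde. No ring is closed. C8 (2S in 13) and C7 (3S in 13) are both fixed in the C–C bond-forming event by the chiral zirconium binaphtholate, which selects the aldehyde face and the approach of the enol and is expected to favour the erythro adduct, while the distant dioxolane centre exerts no control. The step needs aldol capture to win over the 1,2-proton shift, over carbonyl ylide formation from 9 and over direct addition of 10 to the activated aldehyde; the para acetoxy group makes 9 a better electrophile and a poorer ylide donor than syringaldehyde itself, the two ortho methoxy groups crowd the oxonium centre and should slow the proton shift, and syringe-pump addition keeps free 10 scarce.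

Step 7
Reactants: 13 ethyl (2S,3S)-3-(4-acetoxy-3,5-dimethoxyphenyl)-2-[4-[[(4S)-2,2-dimethyl-1,3-dioxolan-4-yl]methyl]-2,6-dimethoxyphenoxy]-3-hydroxypropanoate
Product: 14 ethyl (2S,3S)-3-(4-acetoxy-3,5-dimethoxyphenyl)-2-[4-[(2S)-2,3-dihydroxypropyl]-2,6-dimethoxyphenoxy]-3-hydroxypropanoate
Conditions: AcOH/H2O 4:1, 35 °C
Reagents that add atoms: none
Why: Acid-catalysed hydrolysis of the isopropylidene acetal frees the 1,2-diol, while the para acetoxy group on ring A and the ester on C8 disfavour a benzylic cation at C7, so the carbinol should not epimerise and the ethyl ester and aryl acetate survive the dilute carboxylic acid.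

Step 8
Reactants: 14 ethyl (2S,3S)-3-(4-acetoxy-3,5-dimethoxyphenyl)-2-[4-[(2S)-2,3-dihydroxypropyl]-2,6-dimethoxyphenoxy]-3-hydroxypropanoate
Product: 15 (1S,2R)-2-[4-[(2S)-2,3-dihydroxypropyl]-2,6-dimethoxyphenoxy]-1-(4-hydroxy-3,5-dimethoxyphenyl)propane-1,3-diol (target, 7S,8R,8'S)
Conditions: LiAlH4 (4 equiv), THF, 0 °C → rt; aq potassium sodium tartrate, pH 6
Reagents that add atoms: none
Why: Hydride reduction with LiAlH4 converts the ethyl ester into the C9 primary alcohol and cleaves the aryl acetate to the free phenol in one operation; C7 and C8 take no part, and the ester is reduced faster than its alpha C–H can be removed, so both centres should be kept.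

**Compound list**

1 | 4-bromo-2,6-dimethoxyphenol | COc1cc(Br)cc(OC)c1O | starting material
2 | 2-(benzyloxy)-5-bromo-1,3-dimethoxybenzene | COc1cc(Br)cc(OC)c1OCc1ccccc1 | intermediate
3 | (S)-benzyl glycidyl ether, (2S)-2-[(benzyloxy)methyl]oxirane | C1[C@H](O1)COCc1ccccc1 | starting material
4 | [4-(benzyloxy)-3,5-dimethoxyphenyl]magnesium bromide | COc1cc([Mg]Br)cc(OC)c1OCc1ccccc1 | intermediate (not isolated)
5 | (2S)-1-(benzyloxy)-3-[4-(benzyloxy)-3,5-dimethoxyphenyl]propan-2-ol | COc1cc(C[C@H](O)COCc2ccccc2)cc(OC)c1OCc1ccccc1 | intermediate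
6 | (2S)-3-(4-hydroxy-3,5-dimethoxyphenyl)propane-1,2-diol | COc1cc(C[C@H](O)CO)cc(OC)c1O | intermediate
7 | 4-[[(4S)-2,2-dimethyl-1,3-dioxolan-4-yl]methyl]-2,6-dimethoxyphenol | COc1cc(C[C@H]2COC(C)(C)O2)cc(OC)c1O | intermediate
8 | syringaldehyde (4-hydroxy-3,5-dimethoxybenzaldehyde) | COc1cc(C=O)cc(OC)c1O | starting material
9 | 4-acetoxy-3,5-dimethoxybenzaldehyde | COc1cc(C=O)cc(OC)c1OC(C)=O | intermediate
10 | ethyl diazoacetate | CCOC(=O)C=[N+]=[N-] | starting material
11 | oxonium ylide from 7 and the carbenoid of 10 (free or rhodium-associated), [aryl(hydro)oxonio](ethoxycarbonyl)methanide | CCOC(=O)[CH-][OH+]c1c(OC)cc(C[C@H]2COC(C)(C)O2)cc1OC | intermediate (not isolated)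
12 | ester enol, 1-ethoxy-2-[4-[[(4S)-2,2-dimethyl-1,3-dioxolan-4-yl]methyl]-2,6-dimethoxyphenoxy]ethen-1-ol | CCOC(O)=COc1c(OC)cc(C[C@H]2COC(C)(C)O2)cc1OC | intermediate (not isolated)
13 | ethyl (2S,3S)-3-(4-acetoxy-3,5-dimethoxyphenyl)-2-[4-[[(4S)-2,2-dimethyl-1,3-dioxolan-4-yl]methyl]-2,6-dimethoxyphenoxy]-3-hydroxypropanoate | COc1cc([C@H](O)[C@@H](C(=O)OCC)Oc2c(OC)cc(C[C@H]3COC(C)(C)O3)cc2OC)cc(OC)c1OC(C)=O | intermediate
14 | ethyl (2S,3S)-3-(4-acetoxy-3,5-dimethoxyphenyl)-2-[4-[(2S)-2,3-dihydroxypropyl]-2,6-dimethoxyphenoxy]-3-hydroxypropanoate | COc1cc([C@H](O)[C@@H](C(=O)OCC)Oc2c(OC)cc(C[C@H](O)CO)cc2OC)cc(OC)c1OC(C)=O | intermediate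
15 | (1S,2R)-2-[4-[(2S)-2,3-dihydroxypropyl]-2,6-dimethoxyphenoxy]-1-(4-hydroxy-3,5-dimethoxyphenyl)propane-1,3-diol | COc1cc([C@H](O)[C@@H](CO)Oc2c(OC)cc(C[C@H](O)CO)cc2OC)cc(OC)c1O | target

**Totals**

Total step count: 8. Longest linear sequence: 7 steps (steps 1, 2, 3, 4, 6, 7, 8, from 1 to 15); step 5 is a one-step side branch.

**Steps most likely to fail**

1. Step 6 (proposed new method).
   - What may go wrong: the enol may tautomerise before the aldehyde reaches it, leaving plain O–H insertion. The carbenoid may dimerise or form a carbonyl ylide with 9. The diazo ester may add directly to the zirconium-bound aldehyde. The acetyl group may be transferred under the zirconium alkoxide. Facial selectivity may be poor, or the threo adduct may be preferred.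
   - Fallback (known chemistry, sets out from 7, comes back at 13): O-alkylation of 7 with ethyl bromoacetate (K2CO3, acetone, reflux) should give ethyl 2-[4-[[(4S)-2,2-dimethyl-1,3-dioxolan-4-yl]methyl]-2,6-dimethoxyphenoxy]acetate F1. This is also what plain O–H insertion in step 6 would leave, so material from a failed run can be fed in here. LiN(iPr)2 in THF at −78 °C converts it into lithium 1-ethoxy-2-[4-[[(4S)-2,2-dimethyl-1,3-dioxolan-4-yl]methyl]-2,6-dimethoxyphenoxy]ethen-1-olate F2. Addition of 9 at −78 °C with an acetic acid quench follows; the lithium enolate aldol of aryloxyacetates with benzaldehydes is erythro-selective. Because the remote dioxolane centre does not bias the addition, 13 should form together with ethyl (2R,3R)-3-(4-acetoxy-3,5-dimethoxyphenyl)-2-[4-[[(4S)-2,2-dimethyl-1,3-dioxolan-4-yl]methyl]-2,6-dimethoxyphenoxy]-3-hydroxypropanoate F3. Threo isomers are removed on silica, and 13 is separated from F3 by preparative HPLC on a chiral stationary phase.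

2. Step 2.
   - What may go wrong: magnesium insertion into the electron-rich aryl bromide may be sluggish. Biaryl homocoupling may compete. The epoxide may be opened by bromide from the magnesium salts to a bromohydrin before the aryl group is transferred.
   - Fallback (sets out from 2, comes back at 7, bypassing 5 and 6): bromine–lithium exchange on 2 with n-BuLi (THF, −78 °C) gives [4-(benzyloxy)-3,5-dimethoxyphenyl]lithium F4. This adds to freshly distilled (R)-2,3-O-isopropylideneglyceraldehyde (chiral pool) to give [4-(benzyloxy)-3,5-dimethoxyphenyl][(4R)-2,2-dimethyl-1,3-dioxolan-4-yl]methanol F5 as a mixture of carbinol epimers. Acetylation (Ac2O, pyridine, DMAP) gives [4-(benzyloxy)-3,5-dimethoxyphenyl][(4R)-2,2-dimethyl-1,3-dioxolan-4-yl]methyl acetate F6. Hydrogenolysis (H2, Pd/C, EtOAc) removes the benzylic acetoxy group and the O-benzyl group together, so both epimers converge on 7. The dioxolane carbon keeps its spatial arrangement; its descriptor changes from R to S only because the CH(OAc)Ar substituent becomes CH2Ar.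

3. Step 8.
   - What may go wrong: triol 14 may form insoluble polyalkoxyaluminates that stall the reduction. The C7 alkoxide may undergo retro-aldol cleavage of C7–C8, or C8 may epimerise. The polar pentol may be lost on aluminium salts during work-up.
   - Fallback (sets out from 13, comes back at 15): the order of the last two operations is inverted. LiBH4 (THF, 0 °C → rt) acts on 13, a lipophilic mono-alcohol, reducing the ester and cleaving the aryl acetate to give (1S,2R)-2-[4-[[(4S)-2,2-dimethyl-1,3-dioxolan-4-yl]methyl]-2,6-dimethoxyphenoxy]-1-(4-hydroxy-3,5-dimethoxyphenyl)propane-1,3-diol F7, which should extract cleanly. AcOH/H2O at rt then removes the acetonide to give 15 in a metal-free last step. The price is exposure of the free para-hydroxybenzylic carbinol to acid, so time and temperature are kept low.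

**Further compounds**

F1 | step 6 | ethyl 2-[4-[[(4S)-2,2-dimethyl-1,3-dioxolan-4-yl]methyl]-2,6-dimethoxyphenoxy]acetate | CCOC(=O)COc1c(OC)cc(C[C@H]2COC(C)(C)O2)cc1OC
F2 | step 6 | lithium 1-ethoxy-2-[4-[[(4S)-2,2-dimethyl-1,3-dioxolan-4-yl]methyl]-2,6-dimethoxyphenoxy]ethen-1-olate | CCOC(O[Li])=COc1c(OC)cc(C[C@H]2COC(C)(C)O2)cc1OC
F3 | step 6 | ethyl (2R,3R)-3-(4-acetoxy-3,5-dimethoxyphenyl)-2-[4-[[(4S)-2,2-dimethyl-1,3-dioxolan-4-yl]methyl]-2,6-dimethoxyphenoxy]-3-hydroxypropanoate | COc1cc([C@@H](O)[C@H](C(=O)OCC)Oc2c(OC)cc(C[C@H]3COC(C)(C)O3)cc2OC)cc(OC)c1OC(C)=O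
F4 | step 2 | [4-(benzyloxy)-3,5-dimethoxyphenyl]lithium | COc1cc([Li])cc(OC)c1OCc1ccccc1
F5 | step 2 | [4-(benzyloxy)-3,5-dimethoxyphenyl][(4R)-2,2-dimethyl-1,3-dioxolan-4-yl]methanol (both carbinol epimers) | COc1cc(C(O)[C@H]2COC(C)(C)O2)cc(OC)c1OCc1ccccc1
F6 | step 2 | [4-(benzyloxy)-3,5-dimethoxyphenyl][(4R)-2,2-dimethyl-1,3-dioxolan-4-yl]methyl acetate (both epimers) | COc1cc(C(OC(C)=O)[C@H]2COC(C)(C)O2)cc(OC)c1OCc1ccccc1
F7 | step 8 | (1S,2R)-2-[4-[[(4S)-2,2-dimethyl-1,3-dioxolan-4-yl]methyl]-2,6-dimethoxyphenoxy]-1-(4-hydroxy-3,5-dimethoxyphenyl)propane-1,3-diol | COc1cc([C@H](O)[C@@H](CO)Oc2c(OC)cc(C[C@H]3COC(C)(C)O3)cc2OC)cc(OC)c1O
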